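All runs are simulated with made-up constants, noise included.

**Slowness first.** In the violet run, G's loss slows beyond what G's own decline explains, and a pseudo-first-order rate constant divides that decline out. Over the first 25.0 s it reads 0.00430 s⁻¹, but between 80.0 s and 120 s only 0.00174 s⁻¹, so it is slower by a factor of 2.48.

the same everywhere: G 0.050 M; L 0.050 M; D 0.072 mol%

| run | Z | remark | time |
|---|---|---|---|
| violet | 1.4 equiv | run made earlier |  |
| green | 2.2 equiv | run made earlier |  |
| flask | 1.00 equiv |  | 3.0 min |

| run | time / s | J / % | G / % |
|---|---|---|---|
| violet | 10.0 | 2.5 | 47.9 |
| violet | 25.0 | 4.6 | 44.9 |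
| violet | 50.0 | 8.5 | 41.3 |
| violet | 80.0 | 11.6 | 38.7 |
| violet | 120 | 14.0 | 36.1 |
| green | 20.0 | 4.1 | 46.0 |
| green | 40.0 | 7.7 | 42.5 |
| green | 60.0 | 10.3 | 40.0 |
| green | 80.0 | 10.7 | 37.2 |
| green | 120 | 13.1 | 36.0 |

(each reading ± 0.5 percentage points)

- D is single-handed; G and L are mirror images of each other, charged as a racemate, each of them at the stated concentration
- solid, in amounts per volume of the solution: Z
- what was read earlier has a scatter of 0.5 percentage points, one standard deviation
- at the start none of Z is in solution

* J at 3.0 min, in percent of the G and L together charged
* the change that raises the amount of J at 3.0 min, in percent of the G and L together charged most ("none" if none brings more than 2 percentage points) (Friday's / Saturday's / Monday's / none)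
* amount of J at 3.0 min, in percent of the G and L together charged, after Monday's

- Friday's: doubling the amount of D, all else as stated
- Saturday's: doubling the dissolution coefficient of Z, all else as stated
- Monday's: doubling the solubility of Z, all else as stated

**Two suspects.** Z comes first. The logarithmic fall of G at 120 s in violet, divided by that in green, is 0.992, so you can give the amount of Z a factor near one. The flask's 1.00 equiv lies below both runs, which is a risk I cannot size. I read the slowing as first-order loss of D. The two windows are centred 87.5 s apart, which gives a lifetime of 96.5 s.

**The reach.** Define the reach as the logarithmic fall of G that D delivers by a given time: the starting constant, times the lifetime, times the fraction of D lost by then. The flask's 3.0 min is 1.87 lifetimes, so the reach is 0.351 and J is 14.8%. With dissolved Z held constant, the reach scales with the loading of D. I cannot size Monday's from these runs, so my choice of Friday's is a judgement and not a comparison of the changes.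

**The forecast.** The forecast gives 16% against my 14.8%, names Friday's and puts Monday's at 20%, reasoning that “the amount of solid Z doesn't matter”.

**The result.** The flask gives 15.1% of J. Friday's adds 6.9 percentage points, and Monday's gives 16.8%.

    X + D + G → D + J (k = 5000 L² mol⁻² s⁻¹)
    X + D + L → D + Q (k = 3000 L² mol⁻² s⁻¹)
    Z ⇌ X, rate k3*(cs3 - [X]) while solid is left; crystals form when [X] > cs3 (solubility = 31.0 mM, k = 0.420 s⁻¹)
    D → E (k = 0.0130 s⁻¹)

**The neighbour.** The neighbour flask has 0.029 mol% of D and keeps 9.63% of it at 3.00 min, as the flask keeps 9.63%. Scaling the reach by the loading gives 0.141, hence 6.59% of J. The neighbour flask gives 6.97%.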